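## Structural features

The target is a daucane: a cyclopentane trans-fused to a cycloheptenone (bicyclo[5.3.0]decane). The daucane numbers are used throughout: C1 is the quaternary ring-fusion carbon with the angular methyl, C2 and C3 are the cyclopentane CH2 groups, C4 is the tertiary carbinol carbon with the isopropyl group, C5 is the ring-fusion CH, C6 is CHOH, C7 is the vinylic CH, C8 is the vinylic C–CH3, C9 is the ketone, and C10 is the CH2 between C9 and C1.

There are four stereocentres, (1R,4R,5S,6S). C4, C5 and C6 are contiguous and C1 is adjacent to C5. The angular methyl and the C4 oxygen are on one face (β); H-5 and the C6 hydroxyl are on the other (α), so the ring fusion is trans.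

The seven-membered ring carries a γ-hydroxy-α-methyl enone, C6(OH)–C7=C8(CH3)–C9(=O), and C10 is a neopentyl CH2 next to the quaternary C1. The tertiary C4 oxygen is acylated by 4-hydroxybenzoic acid; the secondary C6 hydroxyl, 1,3 to it, is free.

The fragile points are:
- the hindered tertiary ester, which can migrate to the C6 hydroxyl under base and can ionise under strong acid;
- the β-oxygenated ketone relationships (C4/C6 in intermediates, C6/C9 in the target);
- the free phenol.

The real difficulty is the seven-membered ring closed onto a quaternary stereocentre, the trans fusion, and the distinction between two carbonyl positions (C4 and C9) during the construction of the tertiary ester.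

The key step exploits how the seven-membered ring divides. The four-carbon unit C7–C6–C5–C1 is the diene of a 2-vinylcyclopentene. The three-carbon unit C8–C9–C10 carries oxygen on its central carbon, which is the pattern of a 2-siloxyvinyl carbenoid.

## Logic of the disconnections

In one sentence: the route is a rhodium-catalysed enantioselective cyclopropanation/divinylcyclopropane rearrangement (formal [4+3] cycloaddition) of 4 with 7.

**24 ⇒ 23.** The C6 O–Si bond is cut. The silyl ether keeps the C6 oxygen from retro-aldol and acylation chemistry earlier on. The forward step must be non-basic, because the tertiary ester sits 1,3 to the liberated hydroxyl.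

**23 ⇒ 20.** The C7=C8 π bond is removed (two C–H bonds restored). This places the enone last, after every step that a conjugated ketone would disturb. The forward step needs regiocontrol of the dehydrogenation. The quaternary C1 helps: an enol derivative on the C10 side has no β-hydrogen and cannot give an enone.

**20 ⇒ 18 ⇒ 16.** The C8–CH3 bond is cut and a carboxyl group is put back on C8, so the C9 ketone reappears as the silyl enol ether of a β-keto benzyl ester. This unit is the direct product of the key step. It also masks C9 as an electron-poor, tetrasubstituted alkene while C4 and C5/C6 are elaborated. The forward steps need clean C-methylation of the liberated enolate and a mild decarboxylation; hydrogenolysis of the benzyl ester supplies the latter and unmasks the phenol in the same operation.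

**16 ⇒ 13 + 14.** The C4–isopropyl bond and the C4 O–acyl bond are cut, leaving a cyclopentanone. The tertiary ester is too hindered to be made from the free alcohol late in the route, so the alkoxide from the carbonyl addition is acylated in the same flask. The forward step needs attack on the α face of C4. That face is opposite the angular methyl, and the C6-bearing bond on the adjacent C5 is pseudo-equatorial.

**13 ⇒ 12 ⇒ 11 ⇒ 9.** The C5–H and C6–O bonds are cut together, giving back the C5=C6 alkene (and the ketal at C4). Both bonds are on the α face and cis to each other, which is the signature of hydroboration–oxidation. One step therefore sets C5, C6 and the trans ring fusion. The demand is attack anti to the angular methyl on C1, and no reaction at the C8=C9 siloxy-acrylate.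

**9 ⇒ 4 + 7.** The C7–C8 and C10–C1 bonds are cut. This removes the seven-membered ring and the quaternary stereocentre in one operation and leaves an achiral diene and an achiral diazo ester. The forward step must cyclopropanate only the vinyl group of 4, give the cis-divinylcyclopropane, and control the absolute configuration through the catalyst.

**4 ⇒ 3 ⇒ 2 ⇒ 1 and 7 ⇒ 6 ⇒ 5.** The C6–C7 vinyl bond, the ketal and the C–Br bond are cut back to 1; the enol silyl ether and the diazo group are cut back to 5. These are standard operations on commercial materials.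

## Other disconnections considered

**Alternative 1:** (the first that comes to mind) Cut C7=C8 by ring-closing metathesis. The precursor is the cyclopentane diene A1, which carries a vinyl carbinol at C5 and a methacryloyl-methyl chain at C1; metathesis would give enone A2. The cut removes one bond and no stereocentre. The trans-disposed side chains, the quaternary C1 and the C4 carbinol would each have to be built on the cyclopentane in separate steps beforehand. The chosen plan makes the ring and C1 together and relays the rest from C1.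

**Alternative 2:** Insert C8 as a single carbon into the six-membered ring of the trans-hydrindanone A3. The sequence would be enol silylation towards C7, ethylidene transfer, FeCl3 ring opening and loss of HCl (Saegusa–Ito ring expansion), giving A2. The insertion solves only the ring size. A3 already contains all four stereocentres, and its oxygenation pattern does not map onto the readily available hydrindenones. The enolisation of A3 would also have to be directed away from C10, and the ethylidene carbenoid would have to add to a hindered enol ether.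

**Alternative 3:** Cut C5–C6 and C1–C10 in an oxidopyrylium [5+2] cycloaddition. The ylide from pyranone acetate A4 would add to 1 to give the oxa-bridged adduct A5, and reductive cleavage of the C10–O bond would give the γ-hydroxy enone directly. This is the shortest way to the enone functionality. However, suprafacial addition to a ring alkene necessarily gives the cis ring fusion. C5 could then be corrected only through β-hydroxy-ketone intermediates that are prone to retro-aldol cleavage, and the regiochemistry of the addition to a β,β-disubstituted enone is not secured. The chosen plan leaves C5 as an alkene carbon and sets it later with the trans relationship.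

Key step: step 6

## Assumptions

- The SMILES is taken as written: the 4-hydroxybenzoate is on the tertiary C4 oxygen and the C6 hydroxyl is free.
- Rh2(S-PTAD)4 is written for step 6 on the assumption that its facial preference gives the (1R,2S)-cyclopropane 8 and hence (R)-C1. If the sense is the opposite, the equally available Rh2(R-PTAD)4 is used and nothing else changes.

## Steps

Step 1
Reactants: 1 3-methylcyclopent-2-en-1-one
Product: 2 2-bromo-3-methylcyclopent-2-en-1-one
Conditions: Br2, CH2Cl2, 0 °C; then Et3N, 0 °C → rt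
Reagents that add atoms: bromine BrBr
Why: Bromine addition to the enone followed by amine-induced loss of HBr gives the α-bromo enone (addition–elimination); no stereocentre is formed.

Step 2
Reactants: 2 2-bromo-3-methylcyclopent-2-en-1-one
Product: 3 6-bromo-7-methyl-1,4-dioxaspiro[4.4]non-6-ene
Conditions: HOCH2CH2OH, p-TsOH (cat.), benzene, reflux, Dean–Stark
Reagents that add atoms: ethane-1,2-diol OCCO
Why: Acid-catalysed ketalisation; the α-bromine holds the double bond in place, as is usual for 2-bromocycloalkenone ketals.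

Step 3
Reactants: 3 6-bromo-7-methyl-1,4-dioxaspiro[4.4]non-6-ene
Product: 4 6-ethenyl-7-methyl-1,4-dioxaspiro[4.4]non-6-ene
Conditions: Bu3SnCH=CH2, Pd(PPh3)4 (5 mol%), toluene, 105 °C
Reagents that add atoms: tributyl(vinyl)stannane C=C[Sn](CCCC)(CCCC)CCCC
Why: Stille coupling of the vinyl bromide under neutral conditions that the ketal tolerates; the product is the achiral diene C7=C6–C5=C1.

Step 4
Reactants: 5 benzyl 3-oxobutanoate
Product: 6 benzyl 2-diazo-3-oxobutanoate
Conditions: p-ABSA, Et3N, MeCN, 0 °C → rt
Reagents that add atoms: 4-acetamidobenzenesulfonyl azide CC(=O)Nc1ccc(cc1)S(=O)(=O)N=[N+]=[N-]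
Why: Regitz diazo transfer to the activated methylene of a β-keto ester.

Step 5
Reactants: 6 benzyl 2-diazo-3-oxobutanoate
Product: 7 benzyl 3-[(tert-butyldimethylsilyl)oxy]-2-diazobut-3-enoate
Conditions: TBSOTf, Et3N, CH2Cl2, 0 °C
Reagents that add atoms: tert-butyldimethylsilyl trifluoromethanesulfonate CC(C)(C)[Si](C)(C)OS(=O)(=O)C(F)(F)F
Why: Soft enolisation and O-silylation of the acetyl group give the 2-siloxyvinyl diazoacetate, the standard precursor of a donor/acceptor vinylcarbenoid.

Step 6
Reactants: 4 6-ethenyl-7-methyl-1,4-dioxaspiro[4.4]non-6-ene; 7 benzyl 3-[(tert-butyldimethylsilyl)oxy]-2-diazobut-3-enoate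
Product: 9 benzyl (1R)-9-(tert-butyldimethylsilyloxy)-4,4-ethylenedioxy-1-methylbicyclo[5.3.0]deca-5,8-diene-8-carboxylate (daucane numbering), via cis-divinylcyclopropane 8 (not isolated)
Conditions: Rh2(S-PTAD)4 (1 mol%), 4 (1.5 equiv), slow addition of 7, hexanes, −20 °C → rt; then heptane, 80 °C
Reagents that add atoms: none
Why: This is the tandem cyclopropanation/divinylcyclopropane (Cope) rearrangement, the rhodium-vinylcarbenoid formal [4+3] cycloaddition, which is established for 2-methyl-1-vinylcycloalkenes with 2-siloxyvinyl diazoacetates. The donor/acceptor carbenoid from 7 adds only to the monosubstituted C6=C7 vinyl group of 4, because the tetrasubstituted C5=C1 bond is inert to this bulky carbenoid; the cyclopropane C6–C7–C8 closes in a concerted asynchronous step with the siloxyvinyl donor cis to the cyclopentenyl group, so 8 is the cis-divinylcyclopropane. The seven-membered ring then closes by a [3,3]-sigmatropic shift through the obligatory boat transition state: C6–C8 breaks, C10–C1 forms, and the new C8=C9 (silyl enol ether) and C5=C6 bonds are both cis within the ring. C1 is the only stereocentre of 9 and is formed in the Cope step under stereospecific control by cyclopropane carbon C6, because the cyclopentenyl group can reach C10 only with its C5=C1 bond folded over the three-membered ring. The configuration of C6 is set by the chiral catalyst through facial selection of the vinyl group, so the enantiomeric purity of 8 is carried over to C1. The methyl group on C1 is the inside (Z) substituent of the boat and slows the shift, hence the warming; the captodative C8 also lets any trans-cyclopropane epimerise to the reactive cis isomer. The step needs site selectivity (vinyl over ring alkene, secured by sterics), diastereoselectivity (inherent to donor/acceptor carbenoids), enantioselectivity (catalyst), and preference for cyclopropanation over C–H insertion or ylide formation at the ketal oxygens (favoured by the nucleophilic diene terminus and slow addition of 7).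

Step 7
Reactants: 9 benzyl (1R)-9-(tert-butyldimethylsilyloxy)-4,4-ethylenedioxy-1-methylbicyclo[5.3.0]deca-5,8-diene-8-carboxylate
Product: 11 benzyl (1R,5S,6S)-9-(tert-butyldimethylsilyloxy)-4,4-ethylenedioxy-6-hydroxy-1-methylbicyclo[5.3.0]dec-8-ene-8-carboxylate (5α-H and 6α-OH), via C6 alkylborane 10 (not isolated)
Conditions: BH3·SMe2, THF, 0 °C → rt; then NaBO3·4H2O, THF/H2O, rt
Reagents that add atoms: sodium perborate [Na+].[Na+].O[B-]1(O)OO[B-](O)(O)OO1
Why: Hydroboration–oxidation: syn addition places H on the more substituted C5 and boron on C6 from the face opposite the angular methyl of C1, as in Δ5-steroids and related hydrindenes, which fixes the trans ring fusion and the 6α-oxygen together (C–B to C–O with retention). The tetrasubstituted, electron-poor C8=C9 siloxy-acrylate should not react with the electrophilic borane, and perborate is mild enough to leave the enol silyl ether and the benzyl ester intact.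

Step 8
Reactants: 11 benzyl (1R,5S,6S)-9-(tert-butyldimethylsilyloxy)-4,4-ethylenedioxy-6-hydroxy-1-methylbicyclo[5.3.0]dec-8-ene-8-carboxylate
Product: 12 benzyl (1R,5S,6S)-6,9-bis(tert-butyldimethylsilyloxy)-4,4-ethylenedioxy-1-methylbicyclo[5.3.0]dec-8-ene-8-carboxylate
Conditions: TBSOTf, 2,6-lutidine, CH2Cl2, −78 → 0 °C
Reagents that add atoms: tert-butyldimethylsilyl trifluoromethanesulfonate CC(C)(C)[Si](C)(C)OS(=O)(=O)C(F)(F)F
Why: Silylation of the hindered secondary alcohol; the ether blocks retro-aldol cleavage and O-acylation at C6 in the following steps.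

Step 9
Reactants: 12 benzyl (1R,5S,6S)-6,9-bis(tert-butyldimethylsilyloxy)-4,4-ethylenedioxy-1-methylbicyclo[5.3.0]dec-8-ene-8-carboxylate
Product: 13 benzyl (1R,5S,6S)-6,9-bis(tert-butyldimethylsilyloxy)-1-methyl-4-oxobicyclo[5.3.0]dec-8-ene-8-carboxylate
Conditions: PPTS (cat.), acetone/H2O (10:1), 40 °C
Reagents that add atoms: water O
Why: Mild acid hydrolysis of the cyclopentanone dioxolane; the enol silyl ether at C9 is a vinylogous silyl ester and far less acid-labile than a simple silyl enol ether, and the secondary silyl ether is stable to PPTS.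

Step 10
Reactants: 13 benzyl (1R,5S,6S)-6,9-bis(tert-butyldimethylsilyloxy)-1-methyl-4-oxobicyclo[5.3.0]dec-8-ene-8-carboxylate; 14 4-(benzyloxy)benzoyl chloride
Product: 16 benzyl (1R,4R,5S,6S)-4-{[4-(benzyloxy)benzoyl]oxy}-6,9-bis(tert-butyldimethylsilyloxy)-1-methyl-4-(propan-2-yl)bicyclo[5.3.0]dec-8-ene-8-carboxylate, via cerium alkoxide 15 (not isolated)
Conditions: i-PrMgCl, CeCl3 (anhydrous), THF, −78 °C; then 14, DMAP (cat.), −78 °C → rt
Reagents that add atoms: isopropylmagnesium chloride CC(C)[Mg]Cl
Why: Organocerium (Imamoto) 1,2-addition suppresses enolisation and hydride transfer; the nucleophile attacks the C4 ketone from the α face, opposite the 1,3-related angular methyl, so the oxygen ends β (4R). The alkoxide is acylated in the same flask because the free tertiary alcohol would be too hindered to esterify later; the deactivated, hindered C8 ester is not attacked at −78 °C.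

Step 11
Reactants: 16 benzyl (1R,4R,5S,6S)-4-{[4-(benzyloxy)benzoyl]oxy}-6,9-bis(tert-butyldimethylsilyloxy)-1-methyl-4-(propan-2-yl)bicyclo[5.3.0]dec-8-ene-8-carboxylate
Product: 18 benzyl (1R,4R,5S,6S)-4-{[4-(benzyloxy)benzoyl]oxy}-6-(tert-butyldimethylsilyloxy)-1,8-dimethyl-9-oxo-4-(propan-2-yl)bicyclo[5.3.0]decane-8-carboxylate (C8 epimers), via ammonium enolate 17 (not isolated)
Conditions: TBAF (1.1 equiv), MeI (5 equiv), THF, −78 → 0 °C
Reagents that add atoms: iodomethane CI
Why: Fluoride cleaves the activated enol silyl ether much faster than the secondary alkyl silyl ether, and the resulting ammonium β-keto ester enolate is C-methylated (fluoride-mediated alkylation of a silyl enol ether). The configuration at C8 is irrelevant because it is lost in steps 12 and 13.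

Step 12
Reactants: 18 benzyl (1R,4R,5S,6S)-4-{[4-(benzyloxy)benzoyl]oxy}-6-(tert-butyldimethylsilyloxy)-1,8-dimethyl-9-oxo-4-(propan-2-yl)bicyclo[5.3.0]decane-8-carboxylate
Product: 20 (1R,4R,5S,6S)-6-(tert-butyldimethylsilyloxy)-1,8-dimethyl-9-oxo-4-(propan-2-yl)bicyclo[5.3.0]decan-4-yl 4-hydroxybenzoate (C8 epimers), via β-keto acid 19 (not isolated)
Conditions: H2 (1 atm), 10% Pd/C, EtOAc, rt; then 50 °C
Reagents that add atoms: none
Why: Hydrogenolysis removes both benzyl groups; the β-keto acid loses CO2 on gentle warming, leaving the C8 methyl ketone and the free phenol. No alkene is present at this stage and the tertiary ester is not benzylic.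

Step 13
Reactants: 20 (1R,4R,5S,6S)-6-(tert-butyldimethylsilyloxy)-1,8-dimethyl-9-oxo-4-(propan-2-yl)bicyclo[5.3.0]decan-4-yl 4-hydroxybenzoate
Product: 23 (1R,4R,5S,6S)-6-(tert-butyldimethylsilyloxy)-1,8-dimethyl-9-oxo-4-(propan-2-yl)bicyclo[5.3.0]dec-7-en-4-yl 4-hydroxybenzoate, via bis(trimethylsilyl) enol ether 21 (not isolated), via enone aryl silyl ether 22 (not isolated)
Conditions: TMSCl, NaI, Et3N, MeCN, rt; then Pd(OAc)2 (1.1 equiv), MeCN, rt; aq. NH4Cl work-up
Reagents that add atoms: none
Why: Saegusa–Ito oxidation: thermodynamic silylation gives the more substituted C8=C9 enol ether (the phenol is silylated temporarily), and the C8 palladium enolate undergoes β-hydride elimination from C7 to the conjugated endocyclic enone. An enol ether on the C10 side cannot give an enone because C1 is quaternary and has no β-hydrogen, so it only returns the ketone.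

Step 14
Reactants: 23 (1R,4R,5S,6S)-6-(tert-butyldimethylsilyloxy)-1,8-dimethyl-9-oxo-4-(propan-2-yl)bicyclo[5.3.0]dec-7-en-4-yl 4-hydroxybenzoate
Product: 24 (1R,4R,5S,6S)-6-hydroxy-1,8-dimethyl-9-oxo-4-(propan-2-yl)bicyclo[5.3.0]dec-7-en-4-yl 4-hydroxybenzoate, the target, which is (3R,3aS,4S,8aR)-4-hydroxy-6,8a-dimethyl-7-oxo-3-(propan-2-yl)-1,2,3,3a,4,7,8,8a-octahydroazulen-3-yl 4-hydroxybenzoate
Conditions: HF·pyridine, pyridine, THF, 0 °C → rt
Reagents that add atoms: none
Why: Buffered fluoride cleavage of the secondary silyl ether under non-basic conditions, which avoids migration of the tertiary ester to the C6 hydroxyl and leaves the γ-hydroxy enone untouched.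

## Compound list

1 | 3-methylcyclopent-2-en-1-one | CC1=CC(=O)CC1 | starting material
2 | 2-bromo-3-methylcyclopent-2-en-1-one | CC1=C(Br)C(=O)CC1 | intermediate
3 | 6-bromo-7-methyl-1,4-dioxaspiro[4.4]non-6-ene | CC1=C(Br)C2(CC1)OCCO2 | intermediate
4 | 6-ethenyl-7-methyl-1,4-dioxaspiro[4.4]non-6-ene | C=CC1=C(C)CCC12OCCO2 | intermediate
5 | benzyl 3-oxobutanoate | CC(=O)CC(=O)OCc1ccccc1 | starting material
6 | benzyl 2-diazo-3-oxobutanoate | CC(=O)C(=[N+]=[N-])C(=O)OCc1ccccc1 | intermediate
7 | benzyl 3-[(tert-butyldimethylsilyl)oxy]-2-diazobut-3-enoate | C=C(O[Si](C)(C)C(C)(C)C)C(=[N+]=[N-])C(=O)OCc1ccccc1 | intermediate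
8 | benzyl (1R,2S)-1-[1-(tert-butyldimethylsilyloxy)ethenyl]-2-(7-methyl-1,4-dioxaspiro[4.4]non-6-en-6-yl)cyclopropane-1-carboxylate (cis-divinylcyclopropane) | C=C(O[Si](C)(C)C(C)(C)C)[C@@]1(C(=O)OCc2ccccc2)C[C@H]1C1=C(C)CCC12OCCO2 | intermediate (not isolated)
9 | benzyl (1R)-9-(tert-butyldimethylsilyloxy)-4,4-ethylenedioxy-1-methylbicyclo[5.3.0]deca-5,8-diene-8-carboxylate | C1(O[Si](C)(C)C(C)(C)C)=C(C(=O)OCc3ccccc3)CC=C2[C@](C)(CCC24OCCO4)C1 | intermediate
10 | 6α-boranyl adduct of 9 (5α-H, C6–BH2) | C1(O[Si](C)(C)C(C)(C)C)=C(C(=O)OCc3ccccc3)C[C@H](B)[C@@H]2[C@](C)(CCC24OCCO4)C1 | intermediate (not isolated)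
11 | benzyl (1R,5S,6S)-9-(tert-butyldimethylsilyloxy)-4,4-ethylenedioxy-6-hydroxy-1-methylbicyclo[5.3.0]dec-8-ene-8-carboxylate | C1(O[Si](C)(C)C(C)(C)C)=C(C(=O)OCc3ccccc3)C[C@H](O)[C@@H]2[C@](C)(CCC24OCCO4)C1 | intermediate
12 | benzyl (1R,5S,6S)-6,9-bis(tert-butyldimethylsilyloxy)-4,4-ethylenedioxy-1-methylbicyclo[5.3.0]dec-8-ene-8-carboxylate | C1(O[Si](C)(C)C(C)(C)C)=C(C(=O)OCc3ccccc3)C[C@H](O[Si](C)(C)C(C)(C)C)[C@@H]2[C@](C)(CCC24OCCO4)C1 | intermediate
13 | benzyl (1R,5S,6S)-6,9-bis(tert-butyldimethylsilyloxy)-1-methyl-4-oxobicyclo[5.3.0]dec-8-ene-8-carboxylate | C1(O[Si](C)(C)C(C)(C)C)=C(C(=O)OCc3ccccc3)C[C@H](O[Si](C)(C)C(C)(C)C)[C@@H]2[C@](C)(CCC2=O)C1 | intermediate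
14 | 4-(benzyloxy)benzoyl chloride | O=C(Cl)c1ccc(OCc2ccccc2)cc1 | starting material
15 | dichlorocerium(III) (1R,4R,5S,6S)-4-alkoxide from isopropyl addition to 13 | C1(O[Si](C)(C)C(C)(C)C)=C(C(=O)OCc3ccccc3)C[C@H](O[Si](C)(C)C(C)(C)C)[C@@H]2[C@](C)(CC[C@@]2(O[Ce](Cl)Cl)C(C)C)C1 | intermediate (not isolated)
16 | benzyl (1R,4R,5S,6S)-4-{[4-(benzyloxy)benzoyl]oxy}-6,9-bis(tert-butyldimethylsilyloxy)-1-methyl-4-(propan-2-yl)bicyclo[5.3.0]dec-8-ene-8-carboxylate | C1(O[Si](C)(C)C(C)(C)C)=C(C(=O)OCc3ccccc3)C[C@H](O[Si](C)(C)C(C)(C)C)[C@@H]2[C@](C)(CC[C@@]2(OC(=O)c4ccc(OCc5ccccc5)cc4)C(C)C)C1 | intermediate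
17 | tetrabutylammonium C8/C9 enolate of the β-keto benzyl ester | [O-]C1=C(C(=O)OCc3ccccc3)C[C@H](O[Si](C)(C)C(C)(C)C)[C@@H]2[C@](C)(CC[C@@]2(OC(=O)c4ccc(OCc5ccccc5)cc4)C(C)C)C1.CCCC[N+](CCCC)(CCCC)CCCC | intermediate (not isolated)
18 | benzyl (1R,4R,5S,6S)-4-{[4-(benzyloxy)benzoyl]oxy}-6-(tert-butyldimethylsilyloxy)-1,8-dimethyl-9-oxo-4-(propan-2-yl)bicyclo[5.3.0]decane-8-carboxylate (C8 epimers) | O=C1C(C)(C(=O)OCc3ccccc3)C[C@H](O[Si](C)(C)C(C)(C)C)[C@@H]2[C@](C)(CC[C@@]2(OC(=O)c4ccc(OCc5ccccc5)cc4)C(C)C)C1 | intermediate
19 | (1R,4R,5S,6S)-6-(tert-butyldimethylsilyloxy)-4-[(4-hydroxybenzoyl)oxy]-1,8-dimethyl-9-oxo-4-(propan-2-yl)bicyclo[5.3.0]decane-8-carboxylic acid (C8 epimers) | O=C1C(C)(C(O)=O)C[C@H](O[Si](C)(C)C(C)(C)C)[C@@H]2[C@](C)(CC[C@@]2(OC(=O)c4ccc(O)cc4)C(C)C)C1 | intermediate (not isolated)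
20 | (1R,4R,5S,6S)-6-(tert-butyldimethylsilyloxy)-1,8-dimethyl-9-oxo-4-(propan-2-yl)bicyclo[5.3.0]decan-4-yl 4-hydroxybenzoate (C8 epimers) | O=C1C(C)C[C@H](O[Si](C)(C)C(C)(C)C)[C@@H]2[C@](C)(CC[C@@]2(OC(=O)c4ccc(O)cc4)C(C)C)C1 | intermediate
21 | C8=C9 trimethylsilyl enol ether of 20 with the phenol as its trimethylsilyl ether | C1(O[Si](C)(C)C)=C(C)C[C@H](O[Si](C)(C)C(C)(C)C)[C@@H]2[C@](C)(CC[C@@]2(OC(=O)c4ccc(O[Si](C)(C)C)cc4)C(C)C)C1 | intermediate (not isolated)
22 | aryl trimethylsilyl ether of 23 | CC1=C[C@H](O[Si](C)(C)C(C)(C)C)[C@@H]2[C@](C)(CC[C@@]2(OC(=O)c2ccc(O[Si](C)(C)C)cc2)C(C)C)CC1=O | intermediate (not isolated)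
23 | (1R,4R,5S,6S)-6-(tert-butyldimethylsilyloxy)-1,8-dimethyl-9-oxo-4-(propan-2-yl)bicyclo[5.3.0]dec-7-en-4-yl 4-hydroxybenzoate | CC1=C[C@H](O[Si](C)(C)C(C)(C)C)[C@@H]2[C@](C)(CC[C@@]2(OC(=O)c2ccc(O)cc2)C(C)C)CC1=O | intermediate
24 | (3R,3aS,4S,8aR)-4-hydroxy-6,8a-dimethyl-7-oxo-3-(propan-2-yl)-1,2,3,3a,4,7,8,8a-octahydroazulen-3-yl 4-hydroxybenzoate | CC1=C[C@H](O)[C@@H]2[C@](C)(CC[C@@]2(OC(=O)c2ccc(O)cc2)C(C)C)CC1=O | target

## Step count and risks

Total: 14 steps. Longest linear sequence: 12 steps (steps 1–3 and 6–14, from 1); steps 4 and 5 form the two-step side branch to 7.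

**Step 6 (key step).** The most likely failure is insufficient, or reversed, facial discrimination of the hindered, twisted vinyl group by the catalyst, so that 9 forms with low enantiomeric purity. A second weakness is a slow sigmatropic shift because of the inside methyl group. The fallback obtains the absolute configuration by resolution instead of catalyst control. Starting from 4 (with 7), an achiral catalyst, Rh2(OPiv)4, with the same warming should give 9 together with its enantiomer ent-9 F1. Hydroboration as in step 7 then gives 11 together with its enantiomer ent-11 F2. Lipase-mediated acylation (Candida antarctica lipase B, vinyl acetate, MTBE) is expected to convert the (6R)-alcohol F2 into the acetate of ent-11 F3 and leave 11, which is separated and re-enters the route at 11.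

**Step 7.** The most likely failure is borane delivery to the β face, syn to the angular methyl, if the cycloheptadiene folds so that the ring itself shields the α face; this would give the cis-fused C5/C6 isomer. Partial reduction of the siloxy-acrylate is a lesser risk. The fallback replaces the concerted syn addition by a polar conjugate addition with an epimerisable C5. Starting from 9, the ketal is removed (PPTS, wet acetone) to give the C4 ketone conjugated with C5=C6, enone F4. Copper-catalysed conjugate borylation (B2pin2, CuCl, catalytic NaOtBu, a Josiphos-type ligand chosen for α-face delivery, MeOH) places boron on C6 and a proton on C5 to give the β-boryl ketone F5. C5 is now α to the ketone and can be equilibrated towards the trans ring fusion. Perborate oxidation gives the β-hydroxy ketone F6, and silylation (TBSOTf, 2,6-lutidine) returns to the route at 13.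

**Step 9.** The most likely failure is hydrolysis of the C9 enol silyl ether along with the ketal, or acid-induced β-elimination of the C6 silyloxy group. The fallback removes everything acid-labile at C4 and C9 and then re-masks chemoselectively. Starting from 12, aqueous HCl in THF at 0 °C should give the C4-ketone β-keto ester F7. One equivalent of NaH deprotonates only the β-keto ester, and TBSCl re-forms the enol silyl ether, which returns to the route at 13.

**Step 10.** The most likely failure is enolisation of the β-silyloxy ketone (with E1cB loss of the C6 oxygen) or β-hydride transfer from the secondary organometallic instead of addition. Slow acylation of the congested alkoxide is a further risk. The fallback uses an sp2 nucleophile without β-hydrogens and then a hydrogenation. Starting from 13, isopropenylmagnesium bromide/CeCl3 followed by 14 should give the isopropenyl ester F8. Homogeneous hydrogenation of its 1,1-disubstituted alkene (H2, RhCl(PPh3)3, benzene) leaves the benzyl groups and the tetrasubstituted siloxy-acrylate untouched and returns to the route at 16.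

## Further compounds

F1 | step 6 | benzyl (1S)-9-(tert-butyldimethylsilyloxy)-4,4-ethylenedioxy-1-methylbicyclo[5.3.0]deca-5,8-diene-8-carboxylate (ent-9) | C1(O[Si](C)(C)C(C)(C)C)=C(C(=O)OCc3ccccc3)CC=C2[C@@](C)(CCC24OCCO4)C1
F2 | step 6 | benzyl (1S,5R,6R)-9-(tert-butyldimethylsilyloxy)-4,4-ethylenedioxy-6-hydroxy-1-methylbicyclo[5.3.0]dec-8-ene-8-carboxylate (ent-11) | C1(O[Si](C)(C)C(C)(C)C)=C(C(=O)OCc3ccccc3)C[C@@H](O)[C@H]2[C@@](C)(CCC24OCCO4)C1
F3 | step 6 | benzyl (1S,5R,6R)-6-acetoxy-9-(tert-butyldimethylsilyloxy)-4,4-ethylenedioxy-1-methylbicyclo[5.3.0]dec-8-ene-8-carboxylate (acetate of ent-11) | C1(O[Si](C)(C)C(C)(C)C)=C(C(=O)OCc3ccccc3)C[C@@H](OC(C)=O)[C@H]2[C@@](C)(CCC24OCCO4)C1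
F4 | step 7 | benzyl (1R)-9-(tert-butyldimethylsilyloxy)-1-methyl-4-oxobicyclo[5.3.0]deca-5,8-diene-8-carboxylate | C1(O[Si](C)(C)C(C)(C)C)=C(C(=O)OCc3ccccc3)CC=C2[C@](C)(CCC2=O)C1
F5 | step 7 | benzyl (1R,5R,6S)-9-(tert-butyldimethylsilyloxy)-1-methyl-4-oxo-6-(4,4,5,5-tetramethyl-1,3,2-dioxaborolan-2-yl)bicyclo[5.3.0]dec-8-ene-8-carboxylate | C1(O[Si](C)(C)C(C)(C)C)=C(C(=O)OCc3ccccc3)C[C@H](B4OC(C)(C)C(C)(C)O4)[C@@H]2[C@](C)(CCC2=O)C1
F6 | step 7 | benzyl (1R,5S,6S)-9-(tert-butyldimethylsilyloxy)-6-hydroxy-1-methyl-4-oxobicyclo[5.3.0]dec-8-ene-8-carboxylate | C1(O[Si](C)(C)C(C)(C)C)=C(C(=O)OCc3ccccc3)C[C@H](O)[C@@H]2[C@](C)(CCC2=O)C1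
F7 | step 9 | benzyl (1R,5S,6S)-6-(tert-butyldimethylsilyloxy)-1-methyl-4,9-dioxobicyclo[5.3.0]decane-8-carboxylate (C8 epimers, keto form) | O=C1C(C(=O)OCc3ccccc3)C[C@H](O[Si](C)(C)C(C)(C)C)[C@@H]2[C@](C)(CCC2=O)C1
F8 | step 10 | benzyl (1R,4S,5S,6S)-4-{[4-(benzyloxy)benzoyl]oxy}-6,9-bis(tert-butyldimethylsilyloxy)-1-methyl-4-(prop-1-en-2-yl)bicyclo[5.3.0]dec-8-ene-8-carboxylate | C1(O[Si](C)(C)C(C)(C)C)=C(C(=O)OCc3ccccc3)C[C@H](O[Si](C)(C)C(C)(C)C)[C@@H]2[C@](C)(CC[C@@]2(OC(=O)c4ccc(OCc5ccccc5)cc4)C(C)=C)C1
A1 | alternative 1 | 1-{(1R,2S,3R)-2-[(1S)-1-(tert-butyldimethylsilyloxy)prop-2-en-1-yl]-3-hydroxy-1-methyl-3-(propan-2-yl)cyclopentyl}-3-methylbut-3-en-2-one (cyclopentane numbering) | C=C[C@H](O[Si](C)(C)C(C)(C)C)[C@@H]2[C@](C)(CC[C@@]2(O)C(C)C)CC(=O)C(C)=C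
A2 | alternative 1 | (1R,4R,5S,6S)-6-(tert-butyldimethylsilyloxy)-4-hydroxy-1,8-dimethyl-4-(propan-2-yl)bicyclo[5.3.0]dec-7-en-9-one | CC1=C[C@H](O[Si](C)(C)C(C)(C)C)[C@@H]2[C@](C)(CC[C@@]2(O)C(C)C)CC1=O
A3 | alternative 2 | trans-fused 4-(tert-butyldimethylsilyloxy)-3-hydroxy-7a-methyl-3-(propan-2-yl)octahydro-1H-inden-6-one (ring-contracted analogue of A2 lacking C8) | O=C1C[C@H](O[Si](C)(C)C(C)(C)C)[C@@H]2[C@](C)(CC[C@@]2(O)C(C)C)C1
A4 | alternative 3 | 6-acetoxy-4-methyl-2H-pyran-3(6H)-one (racemic) | CC1=CC(OC(C)=O)OCC1=O
A5 | alternative 3 | cis-fused oxa-bridged cycloadduct of the 4-methyl-3-oxidopyrylium ylide with 1 (C6–O–C10 bridge, C4 ketone; endo isomer, one enantiomer drawn) | CC1=C[C@H]2O[C@@H](C1=O)[C@@]1(C)CCC(=O)[C@@H]21
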